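## Retrosynthetic overview
1. The ten-membered carbocycle is closed last by ring-closing metathesis at C1=C10 (vinyl ketone plus methallyl group). The ring size enforces the Z-enone.
2. The C6–C7 bond comes from an indium Barbier (SE2') coupling of a C2–C6 α-acyloxy aldehyde with (R)-3-(bromomethyl)-5-methallylbutenolide. This step creates the exo-methylene trans-lactone, the free 6-OH, and the C6 and C7 stereocentres.
3. The butenolide comes from Brown methallylation of acrolein (sets C8), esterification with 2-(bromomethyl)acrylic acid, and RCM.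
4. The C2–C6 piece comes from Brown anti-crotylation of TBSOCH2CHO (sets C4 and C5). The 5-OH is esterified immediately with (2R,3R)-epoxyangelic acid, made by Sharpless epoxidation, so the ester is the only "protection" at O5.
5. Ring order: oxirane, then butenolide (which becomes the γ-lactone), then cyclodecenone.

Notation and assumption: germacrane numbering is used. The SMILES reads as 4R,5R,6R,7R,8R,2'R,3'R with a 1(10)-Z alkene, a trans-fused 8,12-olide, 4-Me/5-O anti, and 5-O/6-O syn. The C2 carbinol in 18 and 19 is carried as an epimer mixture because step 13 destroys that centre.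

## Route

### Epoxyangelic acid fragment

**Step 1**
- Reactants: 1, methyl angelate (methyl (Z)-2-methylbut-2-enoate)
- Product: 2, (Z)-2-methylbut-2-en-1-ol
- Conditions: DIBAL-H (2.2 equiv), CH2Cl2, −78 to 0 °C; Rochelle salt
- Reagents that add atoms: none
- Why: DIBAL-H 1,2-reduction of the enoate proceeds without Z/E isomerisation, so the geometry that becomes the cis C3'-Me/carboxyl relationship of the oxirane is kept.

**Step 2**
- Reactants: 2
- Product: 3, [(2S,3R)-2,3-dimethyloxiran-2-yl]methanol
- Conditions: Ti(OiPr)4, L-(+)-DET, t-BuOOH, 4 Å MS, CH2Cl2, −20 °C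
- Reagents that add atoms: tert-butyl hydroperoxide, CC(C)(C)OO (oxirane O)
- Why: In this Katsuki–Sharpless asymmetric epoxidation, stereospecific syn O-transfer keeps CH2OH cis to the C3 methyl, and L-(+)-tartrate selects the face giving the (2S)-epoxy alcohol, so both oxirane centres are set.

**Step 3**
- Reactants: 3
- Product: 4, (2R,3R)-2,3-dimethyloxirane-2-carboxylic acid (epoxyangelic acid)
- Conditions: RuCl3·xH2O (2 mol %), NaIO4, MeCN/CCl4/H2O, rt
- Reagents that add atoms: water, O; sodium periodate (terminal oxidant/O source), [Na+].[O-]I(=O)(=O)=O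
- Why: Sharpless RuO4 oxidation takes the primary alcohol to the acid without touching the oxirane, and the C2 label changes from S to R only through CIP priorities.

### Bromomethylbutenolide fragment

**Step 4**
- Reactants: 5, acrolein; 6, 2-methylallylmagnesium chloride
- Product: 7, (R)-5-methylhexa-1,5-dien-3-ol
- Conditions: (+)-Ipc2BOMe (from (−)-α-pinene), 6, Et2O, −78 °C to rt; then 5, −78 °C; NaOH, H2O2
- Reagents that add atoms: 2-methylallylmagnesium chloride, C=C(C)C[Mg]Cl
- Why: Brown asymmetric methallylboration goes through a closed chair transition state, and this Ipc antipode attacks the Re face of acrolein to give the (R)-carbinol, which is C8.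

**Step 5**
- Reactants: 7; 8, 2-(bromomethyl)acrylic acid
- Product: 9, (R)-5-methylhexa-1,5-dien-3-yl 2-(bromomethyl)acrylate
- Conditions: DIC, DMAP (5 mol %), CH2Cl2, 0 °C
- Reagents that add atoms: 2-(bromomethyl)acrylic acid, OC(=O)C(=C)CBr
- Why: Steglich esterification acylates at oxygen, so C8 is retained, and low temperature with catalytic DMAP spares the allylic bromide.

**Step 6**
- Reactants: 9
- Product: 10, (R)-3-(bromomethyl)-5-(2-methylallyl)furan-2(5H)-one
- Conditions: Grubbs II (5 mol %), CH2Cl2 (0.01 M), reflux
- Reagents that add atoms: none (ethylene is lost)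
- Why: In this RCM the catalyst loads on the monosubstituted vinyl group and closes onto the acrylate to give the five-membered butenolide, while the methallyl group could only give a cyclobutene or a tetrasubstituted six-ring alkene and is left alone.

### Main line

**Step 7**
- Reactants: 11, (tert-butyldimethylsilyloxy)acetaldehyde; 12, trans-2-butene
- Product: 13, (2R,3R)-1-(tert-butyldimethylsilyloxy)-3-methylpent-4-en-2-ol
- Conditions: 12, KOt-Bu, n-BuLi, THF, −78 to −45 °C; (+)-Ipc2BOMe, −78 °C; BF3·OEt2; 11, −78 °C; NaOH, H2O2
- Reagents that add atoms: trans-2-butene, C/C=C/C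
- Why: In Brown (E)-crotylboration the Zimmerman–Traxler chair converts the E-crotyl geometry into the anti Me/OH relationship, and the Ipc ligands direct Re-face attack, setting C5 (R) and C4 (R).

**Step 8**
- Reactants: 13; 4
- Product: 14, (2R,3R)-1-(TBSO)-3-methylpent-4-en-2-yl (2R,3R)-2,3-dimethyloxirane-2-carboxylate
- Conditions: 4, 2,4,6-Cl3C6H2COCl, Et3N, toluene; then 13, DMAP, rt
- Reagents that add atoms: epoxyangelic acid 4, OC(=O)[C@]1(C)O[C@@H]1C
- Why: Yamaguchi esterification couples the hindered acid and alcohol with all four centres retained, the ester also serves as O5 protection, and minor diastereomers arising from imperfect ee are removed chromatographically here.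

**Step 9**
- Reactants: 14
- Product: 15, (2R,3R)-1-(TBSO)-5-hydroxy-3-methylpentan-2-yl (2R,3R)-2,3-dimethyloxirane-2-carboxylate
- Conditions: 9-BBN, THF, 0 °C to rt; NaBO3·4H2O, H2O
- Reagents that add atoms: sodium perborate, [Na+].[Na+].O[B-]1(O)OO[B-](O)(O)OO1 (hydroxyl O)
- Why: Anti-Markovnikov hydroboration–oxidation acts on the only alkene, 9-BBN ignores the ester, oxirane and silyl ether, and perborate avoids saponification.

**Step 10**
- Reactants: 15
- Product: 16, (2R,3R)-1-(TBSO)-3-methyl-5-oxopentan-2-yl (2R,3R)-2,3-dimethyloxirane-2-carboxylate (C2 aldehyde)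
- Conditions: DMP, NaHCO3, CH2Cl2, 0 °C to rt
- Reagents that add atoms: none
- Why: Buffered Dess–Martin oxidation of the primary alcohol is neutral enough for the oxirane, ester and TBS ether.

**Step 11**
- Reactants: 16; 17, vinylmagnesium bromide
- Product: 18, (2R,3R,5RS)-1-(TBSO)-5-hydroxy-3-methylhept-6-en-2-yl (2R,3R)-2,3-dimethyloxirane-2-carboxylate
- Conditions: 17 (1.1 equiv), THF, −78 °C
- Reagents that add atoms: vinylmagnesium bromide, C=C[Mg]Br
- Why: In this Grignard 1,2-addition the aldehyde reacts far faster at −78 °C than the α-quaternary ester of a secondary alcohol, and the new C2 carbinol mixture does not matter.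

**Step 12**
- Reactants: 18
- Product: 19, (2R,3R,5RS)-1,5-dihydroxy-3-methylhept-6-en-2-yl (2R,3R)-2,3-dimethyloxirane-2-carboxylate
- Conditions: HF·pyridine, pyridine, THF, 0 °C
- Reagents that add atoms: none
- Why: Buffered, non-basic fluoride desilylation removes the primary TBS group while minimising O5-to-O6 acyl migration of the hindered acyl group and opening of the deactivated glycidate oxirane.

**Step 13**
- Reactants: 19
- Product: 20, (2R,3R)-3-methyl-1,5-dioxohept-6-en-2-yl (2R,3R)-2,3-dimethyloxirane-2-carboxylate (C6 aldehyde and C2 vinyl ketone)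
- Conditions: DMP (3 equiv), NaHCO3, CH2Cl2, 0 °C to rt; used at once
- Reagents that add atoms: none
- Why: A double Dess–Martin oxidation converts both alcohols in one pot under neutral conditions, so the α-acyloxy aldehyde centre C5 is not epimerised.

**Step 14**
- Reactants: 20; 10 (1.3 equiv)
- Product: 21, (1R,2R,3R)-1-hydroxy-3-methyl-1-[(2R,3R)-4-methylidene-2-(2-methylallyl)-5-oxooxolan-3-yl]-5-oxohept-6-en-2-yl (2R,3R)-2,3-dimethyloxirane-2-carboxylate
- Conditions: In powder (2 equiv), THF/H2O 1:1, rt
- Reagents that add atoms: bromobutenolide 10, O=C1O[C@H](CC(C)=C)C=C1CBr (Br is lost)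
- Why: In this aldehyde-selective indium Barbier allylation (SE2'), the aldehyde bonds to C7 anti to the C8 side chain to give the trans-lactone (7R), the ring-locked "E-crotyl-type" allylindium reacts through a chair to give the anti product (6R), and this reagent control should override the weak Felkin bias that non-chelating α-oxy aldehydes show under aqueous indium conditions.

**Step 15**
- Reactants: 21
- Product: 22, vicolide D
- Conditions: Hoveyda–Grubbs II (15 mol %, in portions), 2,6-dichlorobenzoquinone (cat.), toluene (0.5 mM), 90 °C, Ar sparge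
- Reagents that add atoms: none (ethylene is lost)
- Why: RCM of the enone with the 1,1-disubstituted alkene forms the trisubstituted C1=C10 bond, the electron-poor exo-methylene lactone is a spectator, a cyclodec-2-enone forms as the less strained Z isomer, and no stereocentre is touched.

## Compound list

| No. | Name | SMILES | Role |
|---|---|---|---|
| 1 | methyl angelate | C/C=C(/C)C(=O)OC | starting material |
| 2 | (Z)-2-methylbut-2-en-1-ol | C/C=C(/C)CO | intermediate |
| 3 | [(2S,3R)-2,3-dimethyloxiran-2-yl]methanol | OC[C@]1(C)O[C@@H]1C | intermediate |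
| 4 | (2R,3R)-2,3-dimethyloxirane-2-carboxylic acid | OC(=O)[C@]1(C)O[C@@H]1C | intermediate |
| 5 | acrolein | C=CC=O | starting material |
| 6 | 2-methylallylmagnesium chloride | C=C(C)C[Mg]Cl | starting material |
| 7 | (R)-5-methylhexa-1,5-dien-3-ol | C=C[C@H](O)CC(C)=C | intermediate |
| 8 | 2-(bromomethyl)acrylic acid | OC(=O)C(=C)CBr | starting material |
| 9 | (R)-5-methylhexa-1,5-dien-3-yl 2-(bromomethyl)acrylate | C=C[C@@H](CC(C)=C)OC(=O)C(=C)CBr | intermediate |
| 10 | (R)-3-(bromomethyl)-5-(2-methylallyl)furan-2(5H)-one | O=C1O[C@H](CC(C)=C)C=C1CBr | intermediate |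
| 11 | (tert-butyldimethylsilyloxy)acetaldehyde | O=CCO[Si](C)(C)C(C)(C)C | starting material |
| 12 | trans-2-butene | C/C=C/C | starting material |
| 13 | (2R,3R)-1-(TBSO)-3-methylpent-4-en-2-ol | C=C[C@@H](C)[C@@H](O)CO[Si](C)(C)C(C)(C)C | intermediate |
| 14 | epoxyangelate of 13 | C=C[C@@H](C)[C@@H](OC(=O)[C@]1(C)O[C@@H]1C)CO[Si](C)(C)C(C)(C)C | intermediate |
| 15 | C2 primary alcohol | OCC[C@@H](C)[C@@H](OC(=O)[C@]1(C)O[C@@H]1C)CO[Si](C)(C)C(C)(C)C | intermediate |
| 16 | C2 aldehyde | O=CC[C@@H](C)[C@@H](OC(=O)[C@]1(C)O[C@@H]1C)CO[Si](C)(C)C(C)(C)C | intermediate |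
| 17 | vinylmagnesium bromide | C=C[Mg]Br | starting material |
| 18 | C2 allylic alcohol (epimers), 6-OTBS | C=CC(O)C[C@@H](C)[C@@H](OC(=O)[C@]1(C)O[C@@H]1C)CO[Si](C)(C)C(C)(C)C | intermediate |
| 19 | C2,C6 diol (C2 epimers) | C=CC(O)C[C@@H](C)[C@@H](OC(=O)[C@]1(C)O[C@@H]1C)CO | intermediate |
| 20 | vinyl ketone aldehyde | C=CC(=O)C[C@@H](C)[C@@H](OC(=O)[C@]1(C)O[C@@H]1C)C=O | intermediate |
| 21 | seco-triene (Barbier product) | C=CC(=O)C[C@@H](C)[C@@H](OC(=O)[C@]1(C)O[C@@H]1C)[C@H](O)[C@H]2C(=C)C(=O)O[C@@H]2CC(C)=C | intermediate |
| 22 | vicolide D | C=C1C(=O)O[C@@H]2C/C(C)=C\C(=O)C[C@@H](C)[C@@H](OC(=O)[C@]3(C)O[C@@H]3C)[C@H](O)[C@@H]12 | target |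

## Step count
- Total steps: 15.
- Longest linear sequence: 11 steps (steps 1–3, then 8–15).
- The carbon backbone takes 9 steps from 11.
- The butenolide branch takes 3 steps and joins at step 14.

## Steps most likely to fail
1. **Step 15, ten-membered enone RCM.** The risks are oligomerisation, slow initiation on two poor olefins, and E/Z leakage. Fallback: close the C1–C2 bond instead.
   - Build the butenolide fragment with a preformed (Z)-vinyl iodide. The iodide comes from (Z)-3-iodo-2-methylprop-2-en-1-ol, made from propargyl alcohol with MeMgBr/CuI and then I2.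
   - Keep C2 as an aldehyde, cyclise by intramolecular Nozaki–Hiyama–Kishi coupling, and oxidise the allylic alcohol with MnO2.
   - The alkene geometry is then fixed before cyclisation.
2. **Step 14, C6 configuration.** Reagent control opposes the polar Felkin preference of the α-acyloxy aldehyde, and the vinyl ketone is exposed to the reaction conditions. Fallback: carry O5 as a chelating PMB ether so that chelation control and reagent control both favour the 5,6-syn product. Then protect 6-OH as a TES ether, remove PMB with DDQ, esterify with 4, run the RCM, and remove TES. This adds 4 steps.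
3. **Steps 12–13, free primary 6-OH next to the 5-ester.** The risks are acyl migration and a labile aldehyde. Fallback: replace 11 with (E)-crotonaldehyde in step 7 so that C6 is carried as a propenyl group. After C2 is oxidised to the enone, chemoselective ozonolysis of the electron-rich 1,2-disubstituted alkene gives 20 directly, and no hydroxyl is ever generated next to the ester.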